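**Retrosynthetic overview**

- Ring A of the flavone (C4a, C5, C6, C7, C8, C8a) bears oxygen on C5 through C8a in the pattern of an acetate-derived chain. It is therefore opened at C4a–C5 to an open-chain 5,7,9-trioxo ester whose C7 oxygen already carries the side chain as an enol ether.
- This chain is assembled and stored as its δ-lactone, a 4-alkoxy-3,5-dimethoxypyran-2-one with the ring oxygen on C8a. C7–O is made by addition–elimination of the side-chain alkoxide on the 4-chloropyranone; C4a–C4 and C3–C2 follow by two enolate acylations.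
- The side-chain alcohol comes from umbelliferone: C8 formylation, alkenyl addition, kinetic resolution (C1''), ene oxidation and chelation-controlled reduction (C2'').
- Ring order: coumarin (bought), pyran-2-one (temporary), ring A (Claisen closure, key step), ring C (cyclodehydration; ring A is symmetric about the C7–C4a axis, so both phenols give the same flavone), then release of the C1'' hydroxyl.

Key step: step 14

Remark: O1'' is carried as its TOM acetal (TOM = [tri(propan-2-yl)silyl]oxymethyl, CH2OSi(iPr)3) because a plain silyl ether would migrate to the neighbouring O2'' alkoxide needed in step 11. ScO stands for the [(1S,2R)-1-(7-methoxy-2-oxo-2H-chromen-8-yl)-3-methyl-1-(TOM-oxy)but-3-en-2-yl]oxy group. C1'' is the side-chain carbon on the coumarin and C2'' the one carrying the isopropenyl group. Flavone numbering is used for the chain, and the enolisable centres C3 (and C8 in 21) are carried as epimer mixtures.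

**Route**

Step 1
Reactants: 1 umbelliferone (7-hydroxy-2H-chromen-2-one)
Product: 2 7-hydroxy-2-oxo-2H-chromene-8-carbaldehyde
Conditions: (CH2)6N4, CF3CO2H, 90 °C; then H2O, 60 °C
Reagents that add atoms: hexamethylenetetramine, C1N2CN3CN1CN(C2)C3; water, O
Why: Duff formylation, in which the iminium ion from the aminal should attack C8, the position ortho to both the phenol and the ring oxygen, and hydrolysis of the imine gives the aldehyde.

Step 2
Reactants: 2 7-hydroxy-2-oxo-2H-chromene-8-carbaldehyde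
Product: 3 7-methoxy-2-oxo-2H-chromene-8-carbaldehyde
Conditions: MeI, K2CO3, acetone, 56 °C
Reagents that add atoms: iodomethane, CI
Why: Williamson O-methylation of the phenoxide, to which the aldehyde and the lactone are inert.

Step 3
Reactants: 3 7-methoxy-2-oxo-2H-chromene-8-carbaldehyde
Product: 4 rac-8-(1-hydroxy-3-methylbut-2-en-1-yl)-7-methoxy-2H-chromen-2-one
Conditions: (CH3)2C=CHMgBr, THF, −78 °C; then aq. NH4Cl
Reagents that add atoms: (2-methylprop-1-en-1-yl)magnesium bromide, CC(C)=C[Mg]Br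
Why: Grignard 1,2-addition to the aldehyde, which at −78 °C should react far faster than the coumarin lactone, creates C1'' as a racemate that is resolved in the next step.

Step 4
Reactants: 4 rac-8-(1-hydroxy-3-methylbut-2-en-1-yl)-7-methoxy-2H-chromen-2-one
Product: 5 8-[(1R)-1-hydroxy-3-methylbut-2-en-1-yl]-7-methoxy-2H-chromen-2-one
Conditions: Ti(OiPr)4, D-(−)-diisopropyl tartrate, tBuOOH (0.6 equiv), 4 Å molecular sieves, CH2Cl2, −20 °C
Reagents that add atoms: none
Why: Sharpless kinetic resolution, in which the titanium tartrate from the D-(−)-ester should epoxidise the (S)-alcohol faster and leave the (R)-alcohol, whose C1'' has the spatial arrangement of the target (aryl outranks alkenyl, so the descriptor is the reverse of that of an alkyl alkenyl carbinol of the same shape).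

Step 5
Reactants: 5 8-[(1R)-1-hydroxy-3-methylbut-2-en-1-yl]-7-methoxy-2H-chromen-2-one
Product: 6 7-methoxy-8-[(1R)-3-methyl-1-(TOM-oxy)but-2-en-1-yl]-2H-chromen-2-one
Conditions: iPr3SiOCH2Cl, iPr2NEt, Bu4NI (cat.), CH2Cl2, 40 °C
Reagents that add atoms: (triisopropylsiloxy)methyl chloride, ClCO[Si](C(C)C)(C(C)C)C(C)C
Why: O-alkylation of the hindered carbinol by the α-chloro ether under amine base (acetal formation through the oxocarbenium ion) leaves C1'' untouched and gives a chelating protecting group that cannot undergo 1,2-migration.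

Step 6
Reactants: 6 7-methoxy-8-[(1R)-3-methyl-1-(TOM-oxy)but-2-en-1-yl]-2H-chromen-2-one
Product: 8 7-methoxy-8-[(1S)-3-methyl-2-oxo-1-(TOM-oxy)but-3-en-1-yl]-2H-chromen-2-one, via C2''-hydroperoxide epimers 7 (not isolated)
Conditions: O2, tetraphenylporphyrin (cat.), hν, CH2Cl2, 0 °C; then Ac2O, pyridine, 0 → 20 °C
Reagents that add atoms: dioxygen, O=O
Why: Schenck ene reaction of singlet oxygen should abstract a methyl hydrogen and place the hydroperoxide on C2'' with the double bond moved into the isopropenyl position, and Kornblum–DeLaMare dehydration of the peracetate converges both C2'' epimers on the enone without a base strong enough to epimerise C1''.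

Step 7
Reactants: 8 7-methoxy-8-[(1S)-3-methyl-2-oxo-1-(TOM-oxy)but-3-en-1-yl]-2H-chromen-2-one
Product: 9 8-[(1S,2R)-2-hydroxy-3-methyl-1-(TOM-oxy)but-3-en-1-yl]-7-methoxy-2H-chromen-2-one
Conditions: Zn(BH4)2, Et2O, −30 °C; then H2O
Reagents that add atoms: none
Why: Chelation-controlled (Cram chelate) 1,2-reduction, in which zinc bridges the ketone and the C1'' acetal oxygen and hydride should add to the carbonyl face opposite the aryl group, setting C2'' as R, anti to the C1'' oxygen.

Step 8
Reactants: 10 methyl methoxyacetate (2 equiv: one molecule as the enolate, one as the acyl donor)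
Product: 11 methyl 2,4-dimethoxy-3-oxobutanoate
Conditions: NaH, THF, 65 °C; then aq. HCl
Reagents that add atoms: methyl methoxyacetate (the second molecule of 10, which serves as the acyl donor), COCC(=O)OC
Why: Claisen self-condensation, in which the sodium enolate of one ester molecule adds to the carbonyl of a second and methoxide leaves, driven by formation of the stabilised β-keto ester enolate.

Step 9
Reactants: 11 methyl 2,4-dimethoxy-3-oxobutanoate; 12 N-methoxy-N-methylacetamide
Product: 14 4-hydroxy-3,5-dimethoxy-6-methyl-2H-pyran-2-one, via methyl 2,4-dimethoxy-3,5-dioxohexanoate 13 (not isolated)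
Conditions: LiN(iPr)2 (2.2 equiv), THF, −78 °C; 12; aq. HCl; then DBU (cat.), PhMe, 80 °C
Reagents that add atoms: none
Why: γ-Acylation of the β-keto ester dianion by the Weinreb amide (the chelated adduct prevents over-addition) followed by lactonisation of the 3,5-dioxo ester through its C5 enol should give the 4-hydroxypyran-2-one.

Step 10
Reactants: 14 4-hydroxy-3,5-dimethoxy-6-methyl-2H-pyran-2-one
Product: 15 4-chloro-3,5-dimethoxy-6-methyl-2H-pyran-2-one
Conditions: POCl3, Et3N, 90 °C
Reagents that add atoms: phosphoryl chloride, O=P(Cl)(Cl)Cl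
Why: Deoxychlorination of the vinylogous acid through its dichlorophosphate (addition–elimination by chloride) gives the vinylogous acid chloride.

Step 11
Reactants: 9 8-[(1S,2R)-2-hydroxy-3-methyl-1-(TOM-oxy)but-3-en-1-yl]-7-methoxy-2H-chromen-2-one; 15 4-chloro-3,5-dimethoxy-6-methyl-2H-pyran-2-one
Product: 16 3,5-dimethoxy-6-methyl-4-(ScO)-2H-pyran-2-one
Conditions: KN(SiMe3)2, THF, −78 °C; then 15, −78 → 0 °C
Reagents that add atoms: none
Why: Nucleophilic vinylic substitution (addition–elimination) of the potassium alkoxide at C4 of the 4-chloropyran-2-one forms the C7–O bond without breaking the carbinol C–O bond, so C2'' keeps its R configuration.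

Step 12
Reactants: 16 3,5-dimethoxy-6-methyl-4-(ScO)-2H-pyran-2-one; 17 N,2-dimethoxy-N-methylacetamide
Product: 18 3,5-dimethoxy-6-(3-methoxy-2-oxopropyl)-4-(ScO)-2H-pyran-2-one
Conditions: LiN(iPr)2 (1.2 equiv), THF, −78 °C; 17; then AcOH
Reagents that add atoms: none
Why: Lateral (vinylogous) deprotonation of the 6-methyl group and acylation of the extended enolate by the Weinreb amide forms C4a–C4, and the tetrahedral adduct survives until the quench so that the more acidic product does not consume the anion.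

Step 13
Reactants: 18 3,5-dimethoxy-6-(3-methoxy-2-oxopropyl)-4-(ScO)-2H-pyran-2-one; 19 methyl 3,4,5-trimethoxybenzoate
Product: 20 1-[3,5-dimethoxy-2-oxo-4-(ScO)-2H-pyran-6-yl]-3-methoxy-4-(3,4,5-trimethoxyphenyl)butane-2,4-dione
Conditions: LiN(iPr)2 (3.3 equiv), THF, −78 → −30 °C; 19; then AcOH
Reagents that add atoms: none
Why: Claisen-type C-acylation of the 1,3-dianion (deprotonated at C4a, then at the methoxy-bearing C3) by the benzoate ester at its more basic terminus C3 forms C3–C2, the third equivalent of base taking up the acidic proton of the product.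

Step 14
Reactants: 20 1-[3,5-dimethoxy-2-oxo-4-(ScO)-2H-pyran-6-yl]-3-methoxy-4-(3,4,5-trimethoxyphenyl)butane-2,4-dione
Product: 22 1-[2,6-dihydroxy-3,5-dimethoxy-4-(ScO)phenyl]-2-methoxy-3-(3,4,5-trimethoxyphenyl)propane-1,3-dione, via open-chain triketo ester 21 (not isolated)
Conditions: Mg(OMe)2, MeOH, 50 °C; then aq. AcOH, 0 °C
Reagents that add atoms: none
Why: Proposed new method: methoxide should open the lactone of 20 at C5 to the magnesium-chelated open-chain (Z)-enol-ether triketo ester 21, whose C4a methylene, the only unsubstituted carbon between two ketones, is enolised and attacks the C5 ester carbonyl; loss of methoxide and tautomerisation of the cyclohexenedione give the arene, which makes the step irreversible. The closest known reaction type is the Mg(OMe)2-mediated isomerisation of 6-(2-oxoalkyl)-4-methoxypyran-2-ones and of 3,5,7-trioxo esters to acylphloroglucinols (biomimetic Claisen folding), which has not been shown for a chain with oxygen on every ring carbon, a β-alkoxy-α-methoxyacrylate as acyl donor and a 2-methoxy-1,3-diketone on the nucleophile side. Ring A closes by a 6-(enolexo)-exo-trig Claisen (Dieckmann-type) condensation that forms C4a–C5. No stereocentre is created, since C8 becomes aromatic, C3 stays an enolisable mixture, and C1'' and C2'' are remote from the reacting sites. The step needs Claisen closure from C4a to beat aldol closure from C8 onto the aroyl ketone, return to the lactone and exchange of the C7 alkoxy group by methoxide: the Z geometry inherited from the lactone holds C5 next to C4a, the aldol adduct at the methoxy-bearing C8 cannot dehydrate to an arene and should revert, re-lactonisation is reversible, and the two flanking methoxy groups and the secondary alkyl group shield C7.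

Step 15
Reactants: 22 1-[2,6-dihydroxy-3,5-dimethoxy-4-(ScO)phenyl]-2-methoxy-3-(3,4,5-trimethoxyphenyl)propane-1,3-dione
Product: 23 5-hydroxy-3,6,8-trimethoxy-7-(ScO)-2-(3,4,5-trimethoxyphenyl)-4H-chromen-4-one
Conditions: NaOAc, AcOH, 100 °C
Reagents that add atoms: none
Why: Acid-catalysed cyclodehydration of the o-hydroxyaryl 1,3-diketone (hemiketal at the aroyl ketone, then loss of water, as in the last stage of a Baker–Venkataraman flavone synthesis) closes ring C, and the two phenols are equivalent by symmetry so that only one flavone can form.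

Step 16
Reactants: 23 5-hydroxy-3,6,8-trimethoxy-7-(ScO)-2-(3,4,5-trimethoxyphenyl)-4H-chromen-4-one
Product: 24 5-hydroxy-7-{[(1S,2R)-1-hydroxy-1-(7-methoxy-2-oxo-2H-chromen-8-yl)-3-methylbut-3-en-2-yl]oxy}-3,6,8-trimethoxy-2-(3,4,5-trimethoxyphenyl)-4H-chromen-4-one
Conditions: Bu4NF, AcOH, THF, 20–40 °C
Reagents that add atoms: none
Why: Fluoride attacks silicon of the silyloxymethyl acetal and the hemiacetal loses formaldehyde, which should free the C1'' alcohol under buffered conditions that spare the coumarin lactone, the allyl aryl ether and the chelated phenol.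

**Compound list**

1 | umbelliferone (7-hydroxy-2H-chromen-2-one) | O=c1ccc2ccc(O)cc2o1 | starting material
2 | 7-hydroxy-2-oxo-2H-chromene-8-carbaldehyde | O=Cc1c(O)ccc2ccc(=O)oc12 | intermediate
3 | 7-methoxy-2-oxo-2H-chromene-8-carbaldehyde | O=Cc1c(OC)ccc2ccc(=O)oc12 | intermediate
4 | rac-8-(1-hydroxy-3-methylbut-2-en-1-yl)-7-methoxy-2H-chromen-2-one | CC(C)=CC(O)c1c(OC)ccc2ccc(=O)oc12 | intermediate
5 | 8-[(1R)-1-hydroxy-3-methylbut-2-en-1-yl]-7-methoxy-2H-chromen-2-one | CC(C)=C[C@@H](O)c1c(OC)ccc2ccc(=O)oc12 | intermediate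
6 | 7-methoxy-8-[(1R)-3-methyl-1-({[tri(propan-2-yl)silyl]oxy}methoxy)but-2-en-1-yl]-2H-chromen-2-one | CC(C)=C[C@@H](OCO[Si](C(C)C)(C(C)C)C(C)C)c1c(OC)ccc2ccc(=O)oc12 | intermediate
7 | 8-[(1S)-2-hydroperoxy-3-methyl-1-({[tri(propan-2-yl)silyl]oxy}methoxy)but-3-en-1-yl]-7-methoxy-2H-chromen-2-one (both C2 epimers) | C=C(C)C(OO)[C@@H](OCO[Si](C(C)C)(C(C)C)C(C)C)c1c(OC)ccc2ccc(=O)oc12 | intermediate
8 | 7-methoxy-8-[(1S)-3-methyl-2-oxo-1-({[tri(propan-2-yl)silyl]oxy}methoxy)but-3-en-1-yl]-2H-chromen-2-one | C=C(C)C(=O)[C@@H](OCO[Si](C(C)C)(C(C)C)C(C)C)c1c(OC)ccc2ccc(=O)oc12 | intermediate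
9 | 8-[(1S,2R)-2-hydroxy-3-methyl-1-({[tri(propan-2-yl)silyl]oxy}methoxy)but-3-en-1-yl]-7-methoxy-2H-chromen-2-one | C=C(C)[C@@H](O)[C@@H](OCO[Si](C(C)C)(C(C)C)C(C)C)c1c(OC)ccc2ccc(=O)oc12 | intermediate
10 | methyl methoxyacetate | COCC(=O)OC | starting material
11 | methyl 2,4-dimethoxy-3-oxobutanoate | COCC(=O)C(OC)C(=O)OC | intermediate
12 | N-methoxy-N-methylacetamide | CC(=O)N(C)OC | starting material
13 | methyl 2,4-dimethoxy-3,5-dioxohexanoate | CC(=O)C(OC)C(=O)C(OC)C(=O)OC | intermediate
14 | 4-hydroxy-3,5-dimethoxy-6-methyl-2H-pyran-2-one | Cc1oc(=O)c(OC)c(O)c1OC | intermediate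
15 | 4-chloro-3,5-dimethoxy-6-methyl-2H-pyran-2-one | Cc1oc(=O)c(OC)c(Cl)c1OC | intermediate
16 | 3,5-dimethoxy-4-{[(1S,2R)-1-(7-methoxy-2-oxo-2H-chromen-8-yl)-3-methyl-1-({[tri(propan-2-yl)silyl]oxy}methoxy)but-3-en-2-yl]oxy}-6-methyl-2H-pyran-2-one | C=C(C)[C@@H](Oc1c(OC)c(C)oc(=O)c1OC)[C@@H](OCO[Si](C(C)C)(C(C)C)C(C)C)c1c(OC)ccc2ccc(=O)oc12 | intermediate
17 | N,2-dimethoxy-N-methylacetamide | COCC(=O)N(C)OC | starting material
18 | 3,5-dimethoxy-6-(3-methoxy-2-oxopropyl)-4-{[(1S,2R)-1-(7-methoxy-2-oxo-2H-chromen-8-yl)-3-methyl-1-({[tri(propan-2-yl)silyl]oxy}methoxy)but-3-en-2-yl]oxy}-2H-pyran-2-one | C=C(C)[C@@H](Oc1c(OC)c(CC(=O)COC)oc(=O)c1OC)[C@@H](OCO[Si](C(C)C)(C(C)C)C(C)C)c1c(OC)ccc2ccc(=O)oc12 | intermediate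
19 | methyl 3,4,5-trimethoxybenzoate | COC(=O)c1cc(OC)c(OC)c(OC)c1 | starting material
20 | 1-(3,5-dimethoxy-4-{[(1S,2R)-1-(7-methoxy-2-oxo-2H-chromen-8-yl)-3-methyl-1-({[tri(propan-2-yl)silyl]oxy}methoxy)but-3-en-2-yl]oxy}-2-oxo-2H-pyran-6-yl)-3-methoxy-4-(3,4,5-trimethoxyphenyl)butane-2,4-dione | C=C(C)[C@@H](Oc1c(OC)c(CC(=O)C(OC)C(=O)c3cc(OC)c(OC)c(OC)c3)oc(=O)c1OC)[C@@H](OCO[Si](C(C)C)(C(C)C)C(C)C)c1c(OC)ccc2ccc(=O)oc12 | intermediate
21 | methyl (2Z)-2,4,8-trimethoxy-3-{[(1S,2R)-1-(7-methoxy-2-oxo-2H-chromen-8-yl)-3-methyl-1-({[tri(propan-2-yl)silyl]oxy}methoxy)but-3-en-2-yl]oxy}-5,7,9-trioxo-9-(3,4,5-trimethoxyphenyl)non-2-enoate | C=C(C)[C@@H](O/C(=C(\OC)C(=O)OC)C(OC)C(=O)CC(=O)C(OC)C(=O)c1cc(OC)c(OC)c(OC)c1)[C@@H](OCO[Si](C(C)C)(C(C)C)C(C)C)c1c(OC)ccc2ccc(=O)oc12 | intermediate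
22 | 1-(2,6-dihydroxy-3,5-dimethoxy-4-{[(1S,2R)-1-(7-methoxy-2-oxo-2H-chromen-8-yl)-3-methyl-1-({[tri(propan-2-yl)silyl]oxy}methoxy)but-3-en-2-yl]oxy}phenyl)-2-methoxy-3-(3,4,5-trimethoxyphenyl)propane-1,3-dione | C=C(C)[C@@H](Oc1c(OC)c(O)c(C(=O)C(OC)C(=O)c3cc(OC)c(OC)c(OC)c3)c(O)c1OC)[C@@H](OCO[Si](C(C)C)(C(C)C)C(C)C)c1c(OC)ccc2ccc(=O)oc12 | intermediate
23 | 5-hydroxy-3,6,8-trimethoxy-7-{[(1S,2R)-1-(7-methoxy-2-oxo-2H-chromen-8-yl)-3-methyl-1-({[tri(propan-2-yl)silyl]oxy}methoxy)but-3-en-2-yl]oxy}-2-(3,4,5-trimethoxyphenyl)-4H-chromen-4-one | C=C(C)[C@@H](Oc1c(OC)c(O)c2c(=O)c(OC)c(-c3cc(OC)c(OC)c(OC)c3)oc2c1OC)[C@@H](OCO[Si](C(C)C)(C(C)C)C(C)C)c1c(OC)ccc2ccc(=O)oc12 | intermediate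
24 | 5-hydroxy-7-{[(1S,2R)-1-hydroxy-1-(7-methoxy-2-oxo-2H-chromen-8-yl)-3-methylbut-3-en-2-yl]oxy}-3,6,8-trimethoxy-2-(3,4,5-trimethoxyphenyl)-4H-chromen-4-one | C=C(C)[C@@H](Oc1c(OC)c(O)c2c(=O)c(OC)c(-c3cc(OC)c(OC)c(OC)c3)oc2c1OC)[C@@H](O)c1c(OC)ccc2ccc(=O)oc12 | target

**Step count and risks**

Total: 16 steps. Longest linear sequence: 13 steps (steps 1–7, then 11–16).

Steps most likely to fail:

1. Step 14. The magnesium enolates of the tricarbonyl chain may close through the aldol or the O-cyclisation (pyranone) manifold, or methoxide may exchange the C7 alkoxy group, faster than C4a adds to the deactivated, fully substituted acrylate ester. The fallback uses known chemistry and closes ring A before the aroyl ketone is present. It sets out from 18, which is given the same Mg(OMe)2/MeOH treatment. 18 is a 6-(2-oxoalkyl)-4-alkoxypyran-2-one, the type for which this lactone-to-acylphloroglucinol isomerisation is established, and it has no second ketone to offer an aldol or pyranone path. This should give 1-[2,6-dihydroxy-3,5-dimethoxy-4-(ScO)phenyl]-2-methoxyethan-1-one F1. The lithium trianion of F1 (LiN(SiMe3)2, THF, −78 °C) is then C-aroylated at the methoxy-bearing carbon with 3,4,5-trimethoxybenzoyl chloride, the one-pot form of the Baker–Venkataraman sequence, which comes back to the route at 22.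

2. Step 11. The hindered secondary alkoxide may attack the lactone carbonyl or deprotonate the 6-methyl group instead of adding at the doubly flanked C4, so that substitution stalls. The fallback sets out from 8. Reduction with KBH(sBu)3 in THF at −78 °C (Felkin–Anh control, no chelation) should give the C2'' epimer, 8-[(1S,2S)-2-hydroxy-3-methyl-1-(TOM-oxy)but-3-en-1-yl]-7-methoxy-2H-chromen-2-one F2. Mitsunobu coupling of F2 with the acidic hydroxypyranone 14 (PPh3, iPrO2CN=NCO2iPr, THF) then forms the C7–O bond by SN2 inversion at C2'' and comes back to the route at 16.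

3. Step 13. Incomplete second deprotonation, proton transfer from the acidic product to the dianion and attack of the excess amide base on the coumarin lactone may hold the conversion low. The fallback needs no dianion and sets out from 16 and 17. The lithium enolate of 17 (LiN(iPr)2, THF, −78 °C) is added to 3,4,5-trimethoxybenzaldehyde and the aldol is silylated (Et3SiCl, imidazole) to N,2-dimethoxy-N-methyl-3-[(triethylsilyl)oxy]-3-(3,4,5-trimethoxyphenyl)propanamide F3. The lateral lithium anion of 16, formed as in step 12, is acylated by F3 to the ketone 3,5-dimethoxy-6-{3-methoxy-2-oxo-4-[(triethylsilyl)oxy]-4-(3,4,5-trimethoxyphenyl)butyl}-4-(ScO)-2H-pyran-2-one F4. AcOH/THF/H2O removes the triethylsilyl group to give the hydroxy ketone 6-[4-hydroxy-3-methoxy-2-oxo-4-(3,4,5-trimethoxyphenyl)butyl]-3,5-dimethoxy-4-(ScO)-2H-pyran-2-one F5, and Dess–Martin periodinane oxidises the benzylic alcohol, which comes back to the route at 20.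

**Further compounds**

F1 | step 14 | 1-(2,6-dihydroxy-3,5-dimethoxy-4-{[(1S,2R)-1-(7-methoxy-2-oxo-2H-chromen-8-yl)-3-methyl-1-({[tri(propan-2-yl)silyl]oxy}methoxy)but-3-en-2-yl]oxy}phenyl)-2-methoxyethan-1-one | C=C(C)[C@@H](Oc1c(OC)c(O)c(C(=O)COC)c(O)c1OC)[C@@H](OCO[Si](C(C)C)(C(C)C)C(C)C)c1c(OC)ccc2ccc(=O)oc12
F2 | step 11 | 8-[(1S,2S)-2-hydroxy-3-methyl-1-({[tri(propan-2-yl)silyl]oxy}methoxy)but-3-en-1-yl]-7-methoxy-2H-chromen-2-one | C=C(C)[C@H](O)[C@@H](OCO[Si](C(C)C)(C(C)C)C(C)C)c1c(OC)ccc2ccc(=O)oc12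
F3 | step 13 | N,2-dimethoxy-N-methyl-3-[(triethylsilyl)oxy]-3-(3,4,5-trimethoxyphenyl)propanamide (diastereomer mixture) | CON(C)C(=O)C(OC)C(O[Si](CC)(CC)CC)c1cc(OC)c(OC)c(OC)c1
F4 | step 13 | 3,5-dimethoxy-6-{3-methoxy-2-oxo-4-[(triethylsilyl)oxy]-4-(3,4,5-trimethoxyphenyl)butyl}-4-{[(1S,2R)-1-(7-methoxy-2-oxo-2H-chromen-8-yl)-3-methyl-1-({[tri(propan-2-yl)silyl]oxy}methoxy)but-3-en-2-yl]oxy}-2H-pyran-2-one | C=C(C)[C@@H](Oc1c(OC)c(CC(=O)C(OC)C(O[Si](CC)(CC)CC)c3cc(OC)c(OC)c(OC)c3)oc(=O)c1OC)[C@@H](OCO[Si](C(C)C)(C(C)C)C(C)C)c1c(OC)ccc2ccc(=O)oc12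
F5 | step 13 | 6-[4-hydroxy-3-methoxy-2-oxo-4-(3,4,5-trimethoxyphenyl)butyl]-3,5-dimethoxy-4-{[(1S,2R)-1-(7-methoxy-2-oxo-2H-chromen-8-yl)-3-methyl-1-({[tri(propan-2-yl)silyl]oxy}methoxy)but-3-en-2-yl]oxy}-2H-pyran-2-one | C=C(C)[C@@H](Oc1c(OC)c(CC(=O)C(OC)C(O)c3cc(OC)c(OC)c(OC)c3)oc(=O)c1OC)[C@@H](OCO[Si](C(C)C)(C(C)C)C(C)C)c1c(OC)ccc2ccc(=O)oc12
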